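## Retrosynthetic overview

1. Target 20 ⇐ MOM ether 19 ⇐ ketol 18 (C7 carbinol by hydroxyl-directed reduction) ⇐ triol ketal 17 (cis-5,6-diol by hydroxyl-directed osmylation of C5=C6) ⇐ dienol ketal 16. Chromone numbering (O1, C2, C3, C4, C4a, C5–C8, C8a) is used throughout.
2. Key disconnection of 16: bonds C4a–C5 and C7–C8 together, a [3+3] annulation of boronate aldehyde 12 (C4a–B, C8 = CHO) with 3,3-dimethoxycyclopropene 15, driven by opening of the three-membered ring.
3. Enabling feature: on the pyranone ring (O1, C2, C3, C4, C4a, C8a) the metal-bearing C4a and the formyl carbon C8 on C8a are ortho to each other. In the carbocycle (C4a, C5, C6, C7, C8, C8a) C7 lies between two carbinols and can enter at the ketone level as the ketal carbon, while C5/C6 carry a cis-diol and can enter as the strained alkene.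
4. 12 ⇐ kojic acid 1: its enolic OH marks C4a (triflate, then boronate), its free ring CH takes C8 (hydroxymethylation, oxidation), and its CH2OH carries the arylethyl chain (Wittig with MOM-isovanillin 6, hydrogenation).
5. Ring order: the pyranone ring comes with kojic acid; the carbocycle is closed in step 13; no ring is formed afterwards.

Key step: step 13

Remark: the enantiomer of the chiral diene that gives the 8R alcohol in step 13 is chosen by trial.

## Route

Step 1
Reactants: 1 kojic acid (5-hydroxy-2-(hydroxymethyl)-4H-pyran-4-one)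
Product: 2 5-(benzyloxy)-2-(hydroxymethyl)-4H-pyran-4-one
Conditions: BnCl, NaOH, MeOH/H2O, reflux
Reagents that add atoms: benzyl chloride, ClCc1ccccc1
Why: Williamson etherification, in which only the acidic enolic hydroxyl is deprotonated and benzylated while the primary alcohol stays free.

Step 2
Reactants: 2 5-(benzyloxy)-2-(hydroxymethyl)-4H-pyran-4-one
Product: 3 5-(benzyloxy)-2-(chloromethyl)-4H-pyran-4-one
Conditions: SOCl2, CH2Cl2, 0 °C to rt
Reagents that add atoms: thionyl chloride, O=S(Cl)Cl
Why: Chlorodehydroxylation of the activated primary alcohol with thionyl chloride, a standard conversion of kojic acid ethers that leaves the benzyl ether and the pyranone untouched.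

Step 3
Reactants: 3 5-(benzyloxy)-2-(chloromethyl)-4H-pyran-4-one
Product: 4 {[5-(benzyloxy)-4-oxo-4H-pyran-2-yl]methyl}triphenylphosphonium chloride
Conditions: PPh3, toluene, 110 °C
Reagents that add atoms: triphenylphosphine, c1ccc(cc1)P(c1ccccc1)c1ccccc1
Why: SN2 quaternisation of triphenylphosphine by the activated primary chloride should give the Wittig salt, which precipitates from toluene.

Step 4
Reactants: 5 isovanillin (3-hydroxy-4-methoxybenzaldehyde)
Product: 6 4-methoxy-3-(methoxymethoxy)benzaldehyde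
Conditions: MOMCl, iPr2NEt, CH2Cl2, 0 °C to rt
Reagents that add atoms: chloromethyl methyl ether, COCCl
Why: O-alkylation of the phenol to its methoxymethyl acetal, a group that should survive the later base, hydrogenation, palladium, rhodium and osmium steps and leave with acid at the end.

Step 5
Reactants: 4 {[5-(benzyloxy)-4-oxo-4H-pyran-2-yl]methyl}triphenylphosphonium chloride; 6 4-methoxy-3-(methoxymethoxy)benzaldehyde
Product: 7 5-(benzyloxy)-2-{2-[4-methoxy-3-(methoxymethoxy)phenyl]ethenyl}-4H-pyran-4-one (E/Z mixture)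
Conditions: KOtBu, THF, 0 °C to rt
Reagents that add atoms: none
Why: Wittig olefination of the semistabilised ylide with the aromatic aldehyde, where the alkene geometry is irrelevant because the double bond is saturated in the next step.

Step 6
Reactants: 7 5-(benzyloxy)-2-{2-[4-methoxy-3-(methoxymethoxy)phenyl]ethenyl}-4H-pyran-4-one
Product: 8 5-hydroxy-2-{2-[4-methoxy-3-(methoxymethoxy)phenyl]ethyl}-4H-pyran-4-one
Conditions: H2 (1 atm), 10% Pd/C, EtOAc/MeOH, rt
Reagents that add atoms: none
Why: Catalytic hydrogenation should saturate the styryl alkene and hydrogenolyse the enol benzyl ether in one operation, while the vinylogous-ester pyranone ring and the MOM ether are not reduced under these mild conditions.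

Step 7
Reactants: 8 5-hydroxy-2-{2-[4-methoxy-3-(methoxymethoxy)phenyl]ethyl}-4H-pyran-4-one
Product: 9 3-hydroxy-2-(hydroxymethyl)-6-{2-[4-methoxy-3-(methoxymethoxy)phenyl]ethyl}-4H-pyran-4-one
Conditions: 37% aq. HCHO, NaOH (1.1 equiv), H2O/MeOH, rt; then HCl to pH 5
Reagents that add atoms: formaldehyde, C=O
Why: Aldol-type hydroxymethylation of the pyranone enolate at the only free position ortho to the enolic hydroxyl (the future C8a), as known for kojic acid and allomaltol, installs C8.

Step 8
Reactants: 9 3-hydroxy-2-(hydroxymethyl)-6-{2-[4-methoxy-3-(methoxymethoxy)phenyl]ethyl}-4H-pyran-4-one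
Product: 10 2-(hydroxymethyl)-6-{2-[4-methoxy-3-(methoxymethoxy)phenyl]ethyl}-4-oxo-4H-pyran-3-yl trifluoromethanesulfonate
Conditions: PhNTf2, Et3N, CH2Cl2, 0 °C to rt
Reagents that add atoms: N-phenylbis(trifluoromethanesulfonimide), O=S(=O)(N(c1ccccc1)S(=O)(=O)C(F)(F)F)C(F)(F)F
Why: Selective O-sulfonylation, since only the acidic enolic hydroxyl is deprotonated by triethylamine and triflated by the mild triflimide while the primary alcohol is left alone.

Step 9
Reactants: 10 2-(hydroxymethyl)-6-{2-[4-methoxy-3-(methoxymethoxy)phenyl]ethyl}-4-oxo-4H-pyran-3-yl trifluoromethanesulfonate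
Product: 11 2-formyl-6-{2-[4-methoxy-3-(methoxymethoxy)phenyl]ethyl}-4-oxo-4H-pyran-3-yl trifluoromethanesulfonate
Conditions: Dess–Martin periodinane, CH2Cl2, rt
Reagents that add atoms: none
Why: Dess–Martin oxidation of the primary alcohol to the aldehyde under neutral conditions that the vinyl triflate and the MOM ether tolerate.

Step 10
Reactants: 11 2-formyl-6-{2-[4-methoxy-3-(methoxymethoxy)phenyl]ethyl}-4-oxo-4H-pyran-3-yl trifluoromethanesulfonate
Product: 12 6-{2-[4-methoxy-3-(methoxymethoxy)phenyl]ethyl}-4-oxo-3-(4,4,5,5-tetramethyl-1,3,2-dioxaborolan-2-yl)-4H-pyran-2-carbaldehyde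
Conditions: B2pin2, PdCl2(dppf) (5 mol %), KOAc, 1,4-dioxane, 80 °C
Reagents that add atoms: bis(pinacolato)diboron, CC1(C)OB(OC1(C)C)B1OC(C)(C)C(C)(C)O1
Why: Miyaura borylation, in which zerovalent palladium inserts into the vinyl C–OTf bond of the α-triflyloxy enone and acetate-assisted transmetalation with the diboron gives the boronate in the presence of the aldehyde.

Step 11
Reactants: 13 2,3-dichloropropene
Product: 14 1-bromo-3-chloro-2,2-dimethoxypropane
Conditions: NBS, MeOH, H2SO4 (cat.), rt
Reagents that add atoms: N-bromosuccinimide, O=C1CCC(=O)N1Br; methanol, CO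
Why: Bromo-methoxylation of the vinyl chloride (Markovnikov opening of the bromonium ion by methanol) followed by methanolysis of the resulting α-chloro ether gives the dimethyl ketal, a known preparation.

Step 12
Reactants: 14 1-bromo-3-chloro-2,2-dimethoxypropane
Product: 15 3,3-dimethoxycyclopropene
Conditions: NaNH2 (3 equiv), liq. NH3, −50 to −33 °C; then NH4Cl; used fresh
Reagents that add atoms: none
Why: Amide-induced 1,3-elimination to the chlorocyclopropane and then 1,2-dehydrochlorination gives the cyclopropenone ketal, the established route to this reagent.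

Step 13
Reactants: 12 6-{2-[4-methoxy-3-(methoxymethoxy)phenyl]ethyl}-4-oxo-3-(4,4,5,5-tetramethyl-1,3,2-dioxaborolan-2-yl)-4H-pyran-2-carbaldehyde; 15 3,3-dimethoxycyclopropene
Product: 16 (8R)-8-hydroxy-7,7-dimethoxy-2-{2-[4-methoxy-3-(methoxymethoxy)phenyl]ethyl}-7,8-dihydro-4H-chromen-4-one
Conditions: [RhCl(C2H4)2]2 (3 mol %), 2,5-diphenylbicyclo[2.2.2]octa-2,5-diene (7 mol %, whichever enantiomer delivers 8R), KOH (0.2 equiv), degassed 1,4-dioxane/H2O 10:1, 30 °C; 15 (1.5 equiv) added slowly
Reagents that add atoms: none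
Why: Proposed new method: transmetalation of the C4a–B bond of 12 to the hydroxo-rhodium diene complex (monovalent rhodium) gives a 3-pyranonyl-rhodium that adds syn across the strained C=C of 15 (C4a–C5 bond), and the resulting cyclopropyl-rhodium, a vicinal donor–acceptor cyclopropane (two methoxy donors on C7, the vinylogous formyl group on C5 as acceptor), should open by strain-releasing β-carbon elimination of the C5–C7 bond to a 1,1-dimethoxyallyl-rhodium that adds through its ketal carbon C7 to the neighbouring aldehyde (C7–C8 bond) before protonolysis of the rhodium alkoxide closes the cycle. The closest known reaction types are the rhodium-catalysed [3+2] annulation of 2-formylarylboronic acids with alkynes to indenols and the ring-opening [3+3] annulations of cyclopropenes in rhodium-catalysed C–H activation; carborhodation of cyclopropenes by arylboron reagents and carbonyl allylation by allylrhodium species are both documented. The carbocycle (C4a, C5, C6, C7, C8, C8a) is closed in a formal [3+3] annulation whose ring-forming event is a 6-exo-trig allylation of the aldehyde through a rhodium-chelated transition state. The only new stereocenter, C8, is set in this addition by the chiral diene on rhodium, which selects the aldehyde face (antipode chosen to give 8R). The step needs ring opening to outrun protonolysis or 1,2-addition of the cyclopropyl-rhodium and needs attack through C7 rather than C5: the push–pull polarisation of the C5–C7 bond favours the first, a four-membered closure from C5 is excluded, and the symmetrical cyclopropene removes any regiochemical question in the carbometalation.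

Step 14
Reactants: 16 (8R)-8-hydroxy-7,7-dimethoxy-2-{2-[4-methoxy-3-(methoxymethoxy)phenyl]ethyl}-7,8-dihydro-4H-chromen-4-one
Product: 17 (5S,6S,8R)-5,6,8-trihydroxy-7,7-dimethoxy-2-{2-[4-methoxy-3-(methoxymethoxy)phenyl]ethyl}-5,6,7,8-tetrahydro-4H-chromen-4-one (5-, 6- and 8-OH all cis)
Conditions: OsO4 (1.05 equiv), TMEDA (1.1 equiv), CH2Cl2, −78 °C; then aq. Na2SO3, THF, 50 °C
Reagents that add atoms: osmium tetroxide, O=[Os](=O)(=O)=O
Why: Hydroxyl-directed syn-dihydroxylation, in which the pseudoaxial homoallylic C8 hydroxyl hydrogen-bonds the OsO4·TMEDA complex and delivers it to its own face of C5=C6 while the pseudoaxial C7 methoxy group shields the other face, so C5 and C6 should be set cis to the C8 hydroxyl.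

Step 15
Reactants: 17 (5S,6S,8R)-5,6,8-trihydroxy-7,7-dimethoxy-2-{2-[4-methoxy-3-(methoxymethoxy)phenyl]ethyl}-5,6,7,8-tetrahydro-4H-chromen-4-one
Product: 19 (5S,6S,7R,8S)-5,6,7,8-tetrahydroxy-2-{2-[4-methoxy-3-(methoxymethoxy)phenyl]ethyl}-5,6,7,8-tetrahydro-4H-chromen-4-one, via keto-triol 18 (not isolated)
Conditions: AcOH/H2O/THF 3:1:1, 35 °C; evaporate; then Me4NBH(OAc)3, MeCN/AcOH 1:1, −20 °C
Reagents that add atoms: water, O
Why: Mild hydrolysis of the dimethyl ketal gives the C7 ketone, and Evans–Saksena reduction then delivers hydride intramolecularly from the face of the three cis hydroxyls (the axial C5 hydroxyl in a 1,3-relation), which should place the new C7 hydroxyl trans to its neighbours.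

Step 16
Reactants: 19 (5S,6S,7R,8S)-5,6,7,8-tetrahydroxy-2-{2-[4-methoxy-3-(methoxymethoxy)phenyl]ethyl}-5,6,7,8-tetrahydro-4H-chromen-4-one
Product: 20 (5S,6S,7R,8S)-5,6,7,8-tetrahydroxy-2-[2-(3-hydroxy-4-methoxyphenyl)ethyl]-5,6,7,8-tetrahydro-4H-chromen-4-one
Conditions: 3 M HCl, THF/H2O, rt
Reagents that add atoms: none
Why: Acid hydrolysis of the aryl methoxymethyl acetal in an alcohol-free medium should release the phenol without exchange at the carbinol centers.

## Compound list

1 | kojic acid, 5-hydroxy-2-(hydroxymethyl)-4H-pyran-4-one | OCc1cc(=O)c(O)co1 | starting material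
2 | 5-(benzyloxy)-2-(hydroxymethyl)-4H-pyran-4-one | OCc1cc(=O)c(OCc2ccccc2)co1 | intermediate
3 | 5-(benzyloxy)-2-(chloromethyl)-4H-pyran-4-one | ClCc1cc(=O)c(OCc2ccccc2)co1 | intermediate
4 | {[5-(benzyloxy)-4-oxo-4H-pyran-2-yl]methyl}triphenylphosphonium chloride | [Cl-].O=c1cc(C[P+](c2ccccc2)(c2ccccc2)c2ccccc2)occ1OCc1ccccc1 | intermediate
5 | isovanillin, 3-hydroxy-4-methoxybenzaldehyde | COc1ccc(C=O)cc1O | starting material
6 | 4-methoxy-3-(methoxymethoxy)benzaldehyde | COCOc1cc(C=O)ccc1OC | intermediate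
7 | 5-(benzyloxy)-2-{2-[4-methoxy-3-(methoxymethoxy)phenyl]ethenyl}-4H-pyran-4-one (E/Z mixture, E drawn) | COCOc1cc(/C=C/c2cc(=O)c(OCc3ccccc3)co2)ccc1OC | intermediate
8 | 5-hydroxy-2-{2-[4-methoxy-3-(methoxymethoxy)phenyl]ethyl}-4H-pyran-4-one | COCOc1cc(CCc2cc(=O)c(O)co2)ccc1OC | intermediate
9 | 3-hydroxy-2-(hydroxymethyl)-6-{2-[4-methoxy-3-(methoxymethoxy)phenyl]ethyl}-4H-pyran-4-one | COCOc1cc(CCc2cc(=O)c(O)c(CO)o2)ccc1OC | intermediate
10 | 2-(hydroxymethyl)-6-{2-[4-methoxy-3-(methoxymethoxy)phenyl]ethyl}-4-oxo-4H-pyran-3-yl trifluoromethanesulfonate | COCOc1cc(CCc2cc(=O)c(OS(=O)(=O)C(F)(F)F)c(CO)o2)ccc1OC | intermediate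
11 | 2-formyl-6-{2-[4-methoxy-3-(methoxymethoxy)phenyl]ethyl}-4-oxo-4H-pyran-3-yl trifluoromethanesulfonate | COCOc1cc(CCc2cc(=O)c(OS(=O)(=O)C(F)(F)F)c(C=O)o2)ccc1OC | intermediate
12 | 6-{2-[4-methoxy-3-(methoxymethoxy)phenyl]ethyl}-4-oxo-3-(4,4,5,5-tetramethyl-1,3,2-dioxaborolan-2-yl)-4H-pyran-2-carbaldehyde | COCOc1cc(CCc2cc(=O)c(B3OC(C)(C)C(C)(C)O3)c(C=O)o2)ccc1OC | intermediate
13 | 2,3-dichloropropene | ClCC(Cl)=C | starting material
14 | 1-bromo-3-chloro-2,2-dimethoxypropane | COC(CBr)(CCl)OC | intermediate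
15 | 3,3-dimethoxycyclopropene | COC1(OC)C=C1 | intermediate
16 | (8R)-8-hydroxy-7,7-dimethoxy-2-{2-[4-methoxy-3-(methoxymethoxy)phenyl]ethyl}-7,8-dihydro-4H-chromen-4-one | COCOc1cc(CCc2cc(=O)c3c(o2)[C@@H](O)C(OC)(OC)C=C3)ccc1OC | intermediate
17 | (5S,6S,8R)-5,6,8-trihydroxy-7,7-dimethoxy-2-{2-[4-methoxy-3-(methoxymethoxy)phenyl]ethyl}-5,6,7,8-tetrahydro-4H-chromen-4-one | COCOc1cc(CCc2cc(=O)c3c(o2)[C@@H](O)C(OC)(OC)[C@@H](O)[C@H]3O)ccc1OC | intermediate
18 | (5S,6S,8R)-5,6,8-trihydroxy-2-{2-[4-methoxy-3-(methoxymethoxy)phenyl]ethyl}-5,6-dihydro-4H-chromene-4,7(8H)-dione | COCOc1cc(CCc2cc(=O)c3c(o2)[C@@H](O)C(=O)[C@@H](O)[C@H]3O)ccc1OC | intermediate (not isolated)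
19 | (5S,6S,7R,8S)-5,6,7,8-tetrahydroxy-2-{2-[4-methoxy-3-(methoxymethoxy)phenyl]ethyl}-5,6,7,8-tetrahydro-4H-chromen-4-one | COCOc1cc(CCc2cc(=O)c3c(o2)[C@@H](O)[C@H](O)[C@@H](O)[C@H]3O)ccc1OC | intermediate
20 | (5S,6S,7R,8S)-5,6,7,8-tetrahydroxy-2-[2-(3-hydroxy-4-methoxyphenyl)ethyl]-5,6,7,8-tetrahydro-4H-chromen-4-one | COc1ccc(CCc2cc(=O)c3c(o2)[C@@H](O)[C@H](O)[C@@H](O)[C@H]3O)cc1O | target

## Step count and risks

Total step count: 16. Longest linear sequence: 13 steps (1, 2, 3, 5, 6, 7, 8, 9, 10, 13, 14, 15, 16).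

**Step 13 (proposed new method).** The cyclopropyl-rhodium may be protonated or may add directly to the aldehyde with the three-membered ring intact. The allylrhodium may be protonated to a ketene acetal. The boronate may protodeboronate. Face selection at the aldehyde may be poor, or 16 may lose methanol and aromatise.
Fallback, from 11 back to 20, all known chemistry:
- Stille coupling of 11 with tributyl(vinyl)stannane (Pd(PPh3)4, LiCl, dioxane, 90 °C) should give 3-ethenyl-6-{2-[4-methoxy-3-(methoxymethoxy)phenyl]ethyl}-4-oxo-4H-pyran-2-carbaldehyde F1.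
- Brown allylboration with the (Z)-γ-(methoxymethoxy)allyl reagent (allyl methoxymethyl ether, sBuLi, B-methoxydiisopinocampheylborane of the required antipode, BF3·OEt2, −78 °C, ethanolamine work-up) should give the syn diol monoether 3-ethenyl-2-[(1S,2R)-1-hydroxy-2-(methoxymethoxy)but-3-en-1-yl]-6-{2-[4-methoxy-3-(methoxymethoxy)phenyl]ethyl}-4H-pyran-4-one F2 under reagent control.
- Ring-closing metathesis with the second-generation Grubbs catalyst (CH2Cl2, 40 °C) should give (7R,8S)-8-hydroxy-7-(methoxymethoxy)-2-{2-[4-methoxy-3-(methoxymethoxy)phenyl]ethyl}-7,8-dihydro-4H-chromen-4-one F3.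
- Catalytic OsO4 with N-methylmorpholine N-oxide (acetone/H2O) should add anti to the allylic C7 ether to give (5S,6S,7R,8S)-5,6,8-trihydroxy-7-(methoxymethoxy)-2-{2-[4-methoxy-3-(methoxymethoxy)phenyl]ethyl}-5,6,7,8-tetrahydro-4H-chromen-4-one F4.
- 3 M HCl in THF/H2O should remove both methoxymethyl groups to give 20.

**Step 15.** The ketal flanked by two carbinols may hydrolyse slowly, which would let the free ketol isomerise through its enediol or eliminate. Hydride delivery may also leak to the all-cis C7 epimer.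
Fallback, from 17 back to 19: the ketal is cleaved under near-neutral conditions (CeCl3·7H2O, NaI, MeCN) and ketol 18 is isolated. It is then reduced under catalyst control with a ketoreductase (NADPH, glucose and glucose dehydrogenase for recycling, phosphate buffer pH 7, 30 °C) chosen by screening for the 7R alcohol. No new compound is made.

**Step 14.** Hydrogen-bond delivery from the homoallylic hydroxyl may be too weak, giving poor facial selectivity in the osmylation.
Fallback, from 16 back to 17:
- Hydroxyl-directed epoxidation (VO(acac)2, tBuOOH, CH2Cl2) should give the syn epoxide (5S,6S,8R)-5,6-epoxy-8-hydroxy-7,7-dimethoxy-2-{2-[4-methoxy-3-(methoxymethoxy)phenyl]ethyl}-5,6,7,8-tetrahydro-4H-chromen-4-one F5.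
- Halide-catalysed CO2 insertion (CO2 1 atm, Bu4NBr cat., 60 °C) should convert it with overall retention (double inversion at C5) into the cis-fused cyclic carbonate of 17, F6.
- K2CO3 in MeOH should then release 17.

## Further compounds

F1 | step 13 | 3-ethenyl-6-{2-[4-methoxy-3-(methoxymethoxy)phenyl]ethyl}-4-oxo-4H-pyran-2-carbaldehyde | COCOc1cc(CCc2cc(=O)c(C=C)c(C=O)o2)ccc1OC
F2 | step 13 | 3-ethenyl-2-[(1S,2R)-1-hydroxy-2-(methoxymethoxy)but-3-en-1-yl]-6-{2-[4-methoxy-3-(methoxymethoxy)phenyl]ethyl}-4H-pyran-4-one | COCOc1cc(CCc2cc(=O)c(C=C)c(o2)[C@@H](O)[C@H](OCOC)C=C)ccc1OC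
F3 | step 13 | (7R,8S)-8-hydroxy-7-(methoxymethoxy)-2-{2-[4-methoxy-3-(methoxymethoxy)phenyl]ethyl}-7,8-dihydro-4H-chromen-4-one | COCOc1cc(CCc2cc(=O)c3c(o2)[C@@H](O)[C@H](OCOC)C=C3)ccc1OC
F4 | step 13 | (5S,6S,7R,8S)-5,6,8-trihydroxy-7-(methoxymethoxy)-2-{2-[4-methoxy-3-(methoxymethoxy)phenyl]ethyl}-5,6,7,8-tetrahydro-4H-chromen-4-one | COCOc1cc(CCc2cc(=O)c3c(o2)[C@@H](O)[C@H](OCOC)[C@@H](O)[C@H]3O)ccc1OC
F5 | step 14 | (5S,6S,8R)-5,6-epoxy-8-hydroxy-7,7-dimethoxy-2-{2-[4-methoxy-3-(methoxymethoxy)phenyl]ethyl}-5,6,7,8-tetrahydro-4H-chromen-4-one | COCOc1cc(CCc2cc(=O)c3c(o2)[C@@H](O)C(OC)(OC)[C@H]4O[C@@H]34)ccc1OC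
F6 | step 14 | 5,6-O-carbonyl derivative (cis-fused cyclic carbonate) of (5S,6S,8R)-triol ketal 17 | COCOc1cc(CCc2cc(=O)c3c(o2)[C@@H](O)C(OC)(OC)[C@H]4OC(=O)O[C@@H]34)ccc1OC
F0 | step 15 | none | none
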